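Ring C (the pyranone) is a β-aryloxy ketone: O1–C2 lies β to the C4 carbonyl, and the only stereocentre, C3, is its α-carbon. Ring C is therefore opened to an acyclic 2-aryl-1-(2-hydroxyaryl)prop-2-en-1-one. In one operation a bifunctional cinchona squaramide should add the ring A phenol oxygen to the methylene terminus (6-endo-trig oxa-Michael, closing O1–C2) and protonate the resulting C3 enol face-selectively, setting (3S). The enone, with the phenol free, is made under neutral conditions by MnO2 oxidation of an allylic alcohol assembled by Shapiro coupling of an acetylchromene hydrazone with a silyl-protected 2,4-dihydroxybenzaldehyde.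

Key step: step 7

Remark: the facial sense of proton delivery by the quinine-derived squaramide is assigned by analogy with thiol addition–protonation; should the first run show the (3R) ketone in excess, the quinidine-derived pseudoenantiomer is used with no other change.

Step 1
Reactants: 1 1-(4-hydroxy-2-methoxyphenyl)ethanone; 2 3-chloro-3-methylbut-1-yne
Product: 3 1-[2-methoxy-4-(2-methylbut-3-yn-2-yloxy)phenyl]ethanone
Conditions: K2CO3, KI, CuI (cat.), acetone, reflux
Reagents that add atoms: none
Why: Copper-assisted O-alkylation of the acidic para-acyl phenoxide with the tertiary propargylic chloride is the standard entry to aryl 1,1-dimethylpropargyl ethers.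

Step 2
Reactants: 3 1-[2-methoxy-4-(2-methylbut-3-yn-2-yloxy)phenyl]ethanone
Product: 6 encecalin [1-(7-methoxy-2,2-dimethyl-2H-chromen-6-yl)ethanone], via allenylphenol 4 (not isolated), via ortho-quinone methide 5 (not isolated)
Conditions: N,N-diethylaniline, 190 °C
Reagents that add atoms: none
Why: Aromatic propargyl Claisen rearrangement to C5 gives allenylphenol 4, whose 1,5-hydrogen shift to ortho-quinone methide 5 and oxa-6π-electrocyclisation should close the 2,2-dimethylpyran; C5 (para to the methoxy group) is preferred over C3, which is flanked by two oxygen substituents.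

Step 3
Reactants: 6 encecalin
Product: 7 (E)-N'-[1-(7-methoxy-2,2-dimethyl-2H-chromen-6-yl)ethylidene]-2,4,6-tri(propan-2-yl)benzenesulfonohydrazide
Conditions: 2,4,6-triisopropylbenzenesulfonyl hydrazide, HCl (cat.), MeOH, rt
Reagents that add atoms: 2,4,6-triisopropylbenzenesulfonyl hydrazide, CC(C)c1cc(C(C)C)c(S(=O)(=O)NN)c(C(C)C)c1
Why: Acid-catalysed condensation of the aryl methyl ketone with the sulfonyl hydrazide should give the (E)-hydrazone (sulfonamide anti to the aryl group), the Shapiro precursor, and the trace of acid is tolerated by the chromene.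

Step 4
Reactants: 8 2,4-dihydroxybenzaldehyde
Product: 9 2-hydroxy-4-[tri(propan-2-yl)silyloxy]benzaldehyde
Conditions: TIPSCl (1.05 equiv), imidazole, CH2Cl2, 0 °C
Reagents that add atoms: triisopropylsilyl chloride (TIPSCl), CC(C)[Si](Cl)(C(C)C)C(C)C
Why: The 4-hydroxyl is the more acidic and is not held in the hydrogen bond to the formyl group, so one equivalent of silyl chloride should silylate it selectively (regioselective silyl ether formation).

Step 5
Reactants: 7 the trisylhydrazone of encecalin; 9 2-hydroxy-4-[tri(propan-2-yl)silyloxy]benzaldehyde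
Product: 12 racemic 1-{2-hydroxy-4-[tri(propan-2-yl)silyloxy]phenyl}-2-(7-methoxy-2,2-dimethyl-2H-chromen-6-yl)prop-2-en-1-ol, via vinyllithium 10 (not isolated), via sodium phenoxide 11 (not isolated)
Conditions: 7 (1.3 equiv), n-BuLi (2.1 equiv per 7), THF, −78 → 0 °C; then −78 °C, 11 (from 9, NaH, THF, 0 °C); aq. NH4Cl
Reagents that add atoms: none
Why: Shapiro reaction, in which double deprotonation of the hydrazone (N–H and the syn methyl group) and loss of sulfinate and N2 give the 1-arylvinyllithium 10, which adds 1,2 to the aldehyde whose phenol is held as sodium phenoxide 11 so that it cannot quench the organolithium; the carbinol centre is racemic and is removed in step 6.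

Step 6
Reactants: 12 the racemic allylic alcohol
Product: 13 1-{2-hydroxy-4-[tri(propan-2-yl)silyloxy]phenyl}-2-(7-methoxy-2,2-dimethyl-2H-chromen-6-yl)prop-2-en-1-one
Conditions: activated MnO2 (excess), CH2Cl2, 0 °C → rt; filtration through Celite, concentration in the cold, used at once
Reagents that add atoms: none
Why: MnO2 oxidises the doubly activated (benzylic and allylic) alcohol under neutral heterogeneous conditions, under which the phenol stays hydrogen-bonded to the new carbonyl and no base is present to trigger ring closure.

Step 7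
Reactants: 13 the 2'-hydroxy α-aryl enone
Product: 15 (3S)-3-(7-methoxy-2,2-dimethyl-2H-chromen-6-yl)-7-[tri(propan-2-yl)silyloxy]-2,3-dihydro-4H-chromen-4-one, via chromen-4-ol enol 14 (not isolated)
Conditions: quinine-derived squaramide (from 9-amino-9-deoxy-epi-quinine and 3,5-bis(trifluoromethyl)aniline, 10 mol %), toluene, −40 °C
Reagents that add atoms: none
Why: Proposed new method: the quinuclidine nitrogen of the catalyst takes up the phenol proton while the squaramide N–H bonds hold the C4 carbonyl, the phenoxide oxygen adds to the unsubstituted methylene terminus of the enone, and the quinuclidinium ion returns its proton to C3 of the squaramide-bound enol/enolate 14 before this leaves the chiral pocket. The closest known reaction types are the cinchona (thio)urea- and squaramide-catalysed conjugate addition–enantioselective protonation of thiols on α-substituted acceptors and the amine–(thio)urea-catalysed intramolecular oxa-Michael cyclisation of phenols to chromans and flavanones; their union on an α-aryl enone with an oxygen nucleophile is the new element. Ring C is closed in the 6-endo-trig mode, the only mode open to the ortho-acyl phenol. The C3 stereocentre is set by the catalyst alone, since no other stereocentre is present: proton delivery to the Re face of C3 in 14 (priorities C4 > C2 > aryl) gives (3S). The step needs enantioface selectivity in the proton transfer, no uncatalysed closure and no racemisation of the α-aryl ketone; the O–H···O=C bond of the ortho-hydroxy ketone should keep the phenol unreactive until the catalyst deprotonates it, the terminal methylene leaves C3 as the only new stereocentre, and low temperature, an apolar solvent and the electron-donating 7-silyloxy group should slow enolisation of the product.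

Step 8
Reactants: 15 the (3S)-7-silyloxy isoflavanone
Product: 16 (3S)-7-hydroxy-3-(7-methoxy-2,2-dimethyl-2H-chromen-6-yl)-2,3-dihydro-4H-chromen-4-one (the target)
Conditions: TBAF, AcOH (1:1.2), THF, 0 °C
Reagents that add atoms: none
Why: Fluoride cleaves the aryl silyl ether and the acetic acid buffer keeps the medium near neutral, so the C3–H of the α-aryl ketone should not be epimerised and the chromene is untouched (silyl ether deprotection).

Compound list
1 | 1-(4-hydroxy-2-methoxyphenyl)ethanone | CC(=O)c1ccc(O)cc1OC | starting material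
2 | 3-chloro-3-methylbut-1-yne | C#CC(C)(C)Cl | starting material
3 | 1-[2-methoxy-4-(2-methylbut-3-yn-2-yloxy)phenyl]ethanone | CC(=O)c1ccc(OC(C)(C)C#C)cc1OC | intermediate
4 | 1-[4-hydroxy-2-methoxy-5-(3-methylbuta-1,2-dien-1-yl)phenyl]ethanone (allenylphenol) | CC(=O)c1cc(C=C=C(C)C)c(O)cc1OC | intermediate (not isolated)
5 | 4-acetyl-5-methoxy-2-(3-methylbut-2-en-1-ylidene)cyclohexa-3,5-dien-1-one (ortho-quinone methide) | CC(=O)C1=CC(=CC=C(C)C)C(=O)C=C1OC | intermediate (not isolated)
6 | 1-(7-methoxy-2,2-dimethyl-2H-chromen-6-yl)ethanone (encecalin) | CC(=O)c1cc2C=CC(C)(C)Oc2cc1OC | intermediate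
7 | (E)-N'-[1-(7-methoxy-2,2-dimethyl-2H-chromen-6-yl)ethylidene]-2,4,6-tri(propan-2-yl)benzenesulfonohydrazide | C/C(=N\NS(=O)(=O)c1c(C(C)C)cc(C(C)C)cc1C(C)C)c1cc2C=CC(C)(C)Oc2cc1OC | intermediate
8 | 2,4-dihydroxybenzaldehyde | O=Cc1ccc(O)cc1O | starting material
9 | 2-hydroxy-4-[tri(propan-2-yl)silyloxy]benzaldehyde | O=Cc1ccc(O[Si](C(C)C)(C(C)C)C(C)C)cc1O | intermediate
10 | [1-(7-methoxy-2,2-dimethyl-2H-chromen-6-yl)ethenyl]lithium | [Li]C(=C)c1cc2C=CC(C)(C)Oc2cc1OC | intermediate (not isolated)
11 | sodium 2-formyl-5-[tri(propan-2-yl)silyloxy]phenolate | [Na+].[O-]c1cc(O[Si](C(C)C)(C(C)C)C(C)C)ccc1C=O | intermediate (not isolated)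
12 | racemic 1-{2-hydroxy-4-[tri(propan-2-yl)silyloxy]phenyl}-2-(7-methoxy-2,2-dimethyl-2H-chromen-6-yl)prop-2-en-1-ol | C=C(C(O)c1ccc(O[Si](C(C)C)(C(C)C)C(C)C)cc1O)c1cc2C=CC(C)(C)Oc2cc1OC | intermediate
13 | 1-{2-hydroxy-4-[tri(propan-2-yl)silyloxy]phenyl}-2-(7-methoxy-2,2-dimethyl-2H-chromen-6-yl)prop-2-en-1-one | C=C(C(=O)c1ccc(O[Si](C(C)C)(C(C)C)C(C)C)cc1O)c1cc2C=CC(C)(C)Oc2cc1OC | intermediate
14 | 3-(7-methoxy-2,2-dimethyl-2H-chromen-6-yl)-7-[tri(propan-2-yl)silyloxy]-2H-chromen-4-ol (catalyst-bound enol) | OC1=C(c2cc3C=CC(C)(C)Oc3cc2OC)COc2cc(O[Si](C(C)C)(C(C)C)C(C)C)ccc12 | intermediate (not isolated)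
15 | (3S)-3-(7-methoxy-2,2-dimethyl-2H-chromen-6-yl)-7-[tri(propan-2-yl)silyloxy]-2,3-dihydro-4H-chromen-4-one | COc1cc2c(cc1[C@H]1COc3cc(O[Si](C(C)C)(C(C)C)C(C)C)ccc3C1=O)C=CC(C)(C)O2 | intermediate
16 | (3S)-7-hydroxy-3-(7-methoxy-2,2-dimethyl-2H-chromen-6-yl)-2,3-dihydro-4H-chromen-4-one | COc1cc2c(cc1[C@H]1COc3cc(O)ccc3C1=O)C=CC(C)(C)O2 | target

Total step count: 8. Longest linear sequence: 7 steps (steps 1, 2, 3, 5, 6, 7, 8); step 4 is the only step of the second branch.

Steps most likely to fail

Step 7. The proton transfer to C3 may show poor facial selectivity, an uncatalysed closure may compete, or the amine may slowly racemise the α-aryl ketone once formed. The fallback uses known chemistry and sets out from 13. Triethylamine (cat.) in CH2Cl2 at rt should close the ring without stereocontrol to the racemic ketone F1. Asymmetric transfer hydrogenation under dynamic kinetic resolution (RuCl(p-cymene)[(S,S)-TsDPEN], HCO2H/Et3N 5:2, EtOAc, rt) should funnel the rapidly epimerising ketone into the cis-(3S,4S)-isoflavan-4-ol F2. The chromene double bond is not expected to be reduced. Dess–Martin periodinane (NaHCO3, CH2Cl2, 0 °C) should then reoxidise C4 without touching C3, and the fallback comes back to the route at 15.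

Step 6. The free hydroxy enone may close spontaneously on the oxidant surface or during concentration, or may oligomerise, so that racemic ketone is carried into step 7. The fallback sets out from 12 and gives up isolation of the enone. After the MnO2 oxidation the filtrate is treated with triethylamine so that closure runs to completion to the racemic ketone F1. This is converted (TMSOTf, Et3N, CH2Cl2, 0 °C) into the trimethylsilyl enol ether F3. F3 is then protonated enantioselectively with a BINOL-derived N-triflyl thiophosphoramide (cat.) and phenol (1.1 equiv) in toluene at low temperature, the known catalytic protonation of silyl enol ethers of 2-aryl cyclic ketones. The fallback comes back to the route at 15.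

Step 5. Vinyllithium formation may be incomplete, or the organolithium may be protonated before it adds, which would give the 6-vinylchromene in place of the carbinol. The fallback sets out from 6 and 9 and replaces the organolithium by an organochromium species. KHMDS and PhNTf2 (THF, −78 °C) should convert 6 into the enol triflate F4. Nozaki–Hiyama–Kishi coupling of F4 with aldehyde 9 (CrCl2 in excess, NiCl2 cat., DMF, rt) tolerates the free phenol. The fallback comes back to the route at 12.

Further compounds
F1 | step 7 | racemic 3-(7-methoxy-2,2-dimethyl-2H-chromen-6-yl)-7-[tri(propan-2-yl)silyloxy]-2,3-dihydro-4H-chromen-4-one | COc1cc2c(cc1C1COc3cc(O[Si](C(C)C)(C(C)C)C(C)C)ccc3C1=O)C=CC(C)(C)O2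
F2 | step 7 | (3S,4S)-3-(7-methoxy-2,2-dimethyl-2H-chromen-6-yl)-7-[tri(propan-2-yl)silyloxy]-3,4-dihydro-2H-chromen-4-ol (cis) | COc1cc2c(cc1[C@H]1COc3cc(O[Si](C(C)C)(C(C)C)C(C)C)ccc3[C@H]1O)C=CC(C)(C)O2
F3 | step 6 | 3-(7-methoxy-2,2-dimethyl-2H-chromen-6-yl)-4-(trimethylsilyloxy)-7-[tri(propan-2-yl)silyloxy]-2H-chromene | C[Si](C)(C)OC1=C(c2cc3C=CC(C)(C)Oc3cc2OC)COc2cc(O[Si](C(C)C)(C(C)C)C(C)C)ccc12
F4 | step 5 | 1-(7-methoxy-2,2-dimethyl-2H-chromen-6-yl)ethenyl trifluoromethanesulfonate | C=C(OS(=O)(=O)C(F)(F)F)c1cc2C=CC(C)(C)Oc2cc1OC
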